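Alpha's leftover is substrate: the flask shows 16.6 % target at 40.0 min, so up to 83.4 % of its substrate stands unconverted, yet the readings climb by 0.3 percentage points over the last 15.0 min, and I must decide what goes into this flask at 50 min.

| flask | substrate | capture agent | free catalyst | temperature | remark | time |
|---|---|---|---|---|---|---|
| alpha | 0.30 M | 0.030 M | 22 mM | 60 °C | the very flask that is asked about, followed so far |  |
| delta | 0.20 M | 0.030 M | 22 mM | 66 °C | run made earlier |  |
| flask | 0.30 M | 0.0300 M | 22 mM | 60 °C |  | 50 min |

| run | time / min | target / % |
|---|---|---|
| alpha | 3.00 | 10.0 |
| alpha | 5.00 | 13.1 |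
| alpha | 8.00 | 14.9 |
| alpha | 12.0 | 15.6 |
| alpha | 15.0 | 15.9 |
| alpha | 25.0 | 16.3 |
| alpha | 40.0 | 16.6 |
| delta | 0.200 | 1.8 |
| delta | 0.500 | 4.4 |
| delta | 1.00 | 8.7 |
| delta | 1.50 | 11.4 |
| delta | 2.00 | 13.5 |
| delta | 3.00 | 16.7 |
| delta | 4.00 | 19.2 |

(scatter of a reading: 0.3 percentage points)

- green: change nothing and wait 50 min more
- blue: at 50 min add free catalyst, 100 % of the amount charged, then wait 50 min
- teal: at 50 min add substrate, 50.0 % of the amount charged, then wait 50 min
- amber: at 50 min raise the temperature by 10 K, then wait 50 min

- target, in percent of the substrate first charged, at 50 min
- which option adds most target ("none" when 2 percentage points or less is all one gets) (green / blue / teal / amber / none)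
- target present, in percent of the substrate first charged, after teal
- target present, in percent of the substrate first charged, after amber

- additions leave the volume as it is
- a reading or a percentage of target counts all its forms, free or not

The target in alpha, 49.8 mM, lies below the substrate charge, so I look for another limit. Delta, hotter and with less substrate, has passed alpha's percentage at 19.2 %, but its 38.4 mM is still below alpha's molar figure, so I reckon in molar amounts.

My assumption is that the capture agent takes catalyst one to one. The catalyst charge is below the capture agent charge, which makes catalyst the limiting reagent of the capture and leaves 8.00 mM of capture agent free.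

I treat the catalytic round as a steady state, so that catalyst in it splits steadily between releasing target and being captured. Target gained per capture agent lost then goes as F/[capture agent], and integration gives [target] = F ln([capture agent] at start / [capture agent] at end). Alpha gives 37.7 mM: this is F, the fork concentration, the [capture agent] at which catalyst in the round is as likely to release target as to be captured.

The rule holds no [substrate], so teal gains nothing by it, and once the 22 mM of catalyst is captured, my reckoning leaves waiting and heat no catalyst to act on. I commit to 16.6 % now and after teal and amber, give or take 0.3 points. Blue puts 22 mM of free catalyst against 8.00 mM of capture agent, so taken one to one the capture leaves 14.0 mM of it uncaptured, and I charge free catalyst.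

The forecast, from the same runs, gives 16.8 % now, blue as best, and 17.6 % after teal and 18 % after amber, both above my flat figure, and it reads the stall as “target poisoning the catalyst stoichiometrically”.

The flask gives 16.4 % at 50 min. Blue adds 11 points, while green, teal and amber each add 0 points, so teal ends at 16.4 % and amber at 16.4 %.

    substrate + free catalyst → catalyst intermediate A (k = 0.370 M⁻¹ s⁻¹, Ea = 64.0 kJ mol⁻¹)
    catalyst intermediate A ⇌ catalyst intermediate B (K = 0.770, k = 0.140 s⁻¹, Ea = 90.0 kJ mol⁻¹, ΔH = −67.0 kJ mol⁻¹)
    catalyst intermediate B → free catalyst + target (k = 0.0650 s⁻¹, Ea = 88.0 kJ mol⁻¹)
    catalyst intermediate A + capture agent → trapped intermediate (k = 0.970 M⁻¹ s⁻¹, Ea = 43.0 kJ mol⁻¹)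
    free catalyst + target → free catalyst + over-reaction product (k = 0.0600 M⁻¹ s⁻¹, Ea = 65.0 kJ mol⁻¹)
    free catalyst + target ⇌ idle complex, settled at all times (K = 3.60 M⁻¹, ΔH = −42.0 kJ mol⁻¹)
    (constants at 60 °C)

In the flask the round and the capture ran side by side while free catalyst was there: at 5.00 min free catalyst stood at 2.52 % and the trapped intermediate at 88.3 % of the catalyst charged, and target at 13.0 % of the substrate charged. By 50.0 min the trapped intermediate held >99.9 % of the catalyst, with 27 % of the capture agent and 76 % of the substrate left, and F on that capture agent gives 16.6 % target. On the neighbour flask charged with 0.0088 M of free catalyst, F gives 4.36 %, and that flask holds 4.38 % target, with 71 % of its capture agent left.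

The runs were generated by integration for an exercise, noise included.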